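**Plan**
1. Cuts: O7–H is masked as a silyl ether and the C2–H/C3–H pair is taken back to the C2=C3 flavone. Ring C is then cut at three bonds at once: C4a–C4, C4–C3 and O1–C2.
2. Enabling feature: the ketone carbon C4 carries only its oxygen and bridges C4a and C3, while O1 sits on C8a next to C4a. Ring C is therefore the sum of a 2-iodophenol (ring A, O1), CO (C4) and an ethynylarene (C3, C2, ring B).
3. Ring A piece: the C8–prenyl bond is made by lithiation between the two MOM ethers of resorcinol, followed by C4a–I and O7–Si. Ring B piece: a tertiary propargyl ether of 4-hydroxybenzaldehyde is cyclised, then CHO is converted to C≡CH.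
4. Ring order in the forward direction: the chromene pyran ring closes first (thermal cascade, step 7) and ring C second (step 9). Both benzene rings are bought.
5. Stereochemistry: C2 is the only stereocentre. It is set as S by ligand-controlled copper hydride delivery to C2 of the flat flavone (step 10), and a buffered final desilylation guards it against retro-oxa-Michael racemisation.

Key step: step 9

Assumption: the sense of induction in step 10 is assigned by analogy with cyclic β,β-disubstituted enones, for which the (S)-ligand is taken to deliver hydride to the face of C2 that gives 2S. If a trial on the parent flavone shows the opposite sense, the (R)-ligand is used and nothing else changes.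

**Route**

Step 1
Reactants: 1 resorcinol
Product: 2 1,3-bis(methoxymethoxy)benzene
Conditions: NaH (2.4 equiv), MOMCl (2.3 equiv), DMF, 0 °C to rt
Reagents that add atoms: chloromethyl methyl ether, COCCl
Why: Williamson-type O-alkylation of the bis-phenoxide gives the bis-acetal, whose two MOM oxygens will direct the metalation of step 2.

Step 2
Reactants: 2 1,3-bis(methoxymethoxy)benzene; 3 prenyl bromide (1-bromo-3-methylbut-2-ene)
Product: 5 1,3-bis(methoxymethoxy)-2-(3-methylbut-2-en-1-yl)benzene, via aryllithium 4 (not isolated)
Conditions: n-BuLi, THF, 0 °C to rt; then 3, −78 °C to rt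
Reagents that add atoms: none
Why: Directed ortho-metalation removes the C2 proton, the only one flanked by two coordinating MOM ethers, and the aryllithium displaces bromide at the primary carbon of 3 (SN2), which places the prenyl group between the two oxygens.

Step 3
Reactants: 5 1,3-bis(methoxymethoxy)-2-(3-methylbut-2-en-1-yl)benzene
Product: 6 2-(3-methylbut-2-en-1-yl)benzene-1,3-diol (2-prenylresorcinol)
Conditions: conc. HCl (cat.), MeOH, rt to 40 °C
Reagents that add atoms: none
Why: Acid-catalysed acetal exchange with methanol cleaves aryl MOM ethers faster than dilute acid protonates the trisubstituted alkene, so the diol should be freed without closure to a chroman, as is routine for prenylated phenols.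

Step 4
Reactants: 6 2-prenylresorcinol
Product: 7 4-iodo-2-(3-methylbut-2-en-1-yl)benzene-1,3-diol
Conditions: I2 (1.0 equiv), NaHCO3, THF/H2O, 0 °C
Reagents that add atoms: iodine, II
Why: Electrophilic aromatic iodination of the resorcinolate should outrun reversible iodonium formation at the alkene in aqueous bicarbonate, and because C2 is blocked and C4 and C6 are related by the mirror plane of 6, one equivalent of iodine can give only one mono-iodide.

Step 5
Reactants: 7 4-iodo-2-prenylresorcinol
Product: 8 3-[(tert-butyldimethylsilyl)oxy]-6-iodo-2-(3-methylbut-2-en-1-yl)phenol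
Conditions: TBSCl (1.0 equiv), imidazole, CH2Cl2, 0 °C
Reagents that add atoms: tert-butyldimethylsilyl chloride, CC(C)(C)[Si](C)(C)Cl
Why: Kinetically controlled silylation should pick the hydroxyl with a single ortho substituent over the one wedged between prenyl and iodine, which leaves free exactly the OH next to iodine that becomes O1.

Step 6
Reactants: 9 4-hydroxybenzaldehyde; 10 2-methylbut-3-yn-2-ol
Product: 12 4-[(2-methylbut-3-yn-2-yl)oxy]benzaldehyde, via propargylic trifluoroacetate 11 (not isolated)
Conditions: 10, (CF3CO)2O, DBU, MeCN, 0 °C; then 9, DBU, CuCl2·2H2O (cat.), MeCN, 0 °C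
Reagents that add atoms: none
Why: Copper-catalysed propargylic substitution of the tertiary trifluoroacetate by the phenoxide forms the hindered aryl tert-alkyl ether that a plain SN2 reaction could not, and acidic phenols such as 9 are the best partners for it.

Step 7
Reactants: 12 4-[(2-methylbut-3-yn-2-yl)oxy]benzaldehyde
Product: 13 2,2-dimethyl-2H-chromene-6-carbaldehyde
Conditions: PhNEt2, 190 °C
Reagents that add atoms: none
Why: Aromatic propargyl Claisen rearrangement, 1,5-hydrogen shift and oxa-6π electrocyclisation run as one thermal cascade that closes the pyran ring, and since both ortho positions of 12 are equivalent only one chromene can result.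

Step 8
Reactants: 13 2,2-dimethyl-2H-chromene-6-carbaldehyde
Product: 14 6-ethynyl-2,2-dimethyl-2H-chromene
Conditions: dimethyl (1-diazo-2-oxopropyl)phosphonate, K2CO3, MeOH, rt
Reagents that add atoms: dimethyl (1-diazo-2-oxopropyl)phosphonate, CC(=O)C(=[N+]=[N-])P(=O)(OC)OC
Why: The Seyferth–Gilbert homologation in its Ohira–Bestmann form turns the non-enolisable aryl aldehyde into the terminal alkyne under carbonate/methanol, conditions that do not harm the chromene.

Step 9
Reactants: 8 3-[(tert-butyldimethylsilyl)oxy]-6-iodo-2-prenylphenol; 14 6-ethynyl-2,2-dimethyl-2H-chromene; 15 carbon monoxide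
Product: 18 7-[(tert-butyldimethylsilyl)oxy]-2-(2,2-dimethyl-2H-chromen-6-yl)-8-(3-methylbut-2-en-1-yl)-4H-chromen-4-one, via ynone 16 (not isolated), via enaminone 17 (not isolated)
Conditions: PdCl2(dppf) (5 mol %), CO (5 bar), Et2NH, 80 °C, no copper salt
Reagents that add atoms: none
Why: Pd(0) inserts into the C4a–I bond of 8, CO migrates in to give the aroyl-palladium species, and the amine-assisted palladium acetylide of 14 reductively eliminates ynone 16, which makes C4a–C4 and C4–C3. Diethylamine then adds to C2 of 16 to give the push-pull enaminone 17, and the free ortho hydroxyl replaces the amine at C2 by addition–elimination, which makes O1–C2 and closes ring C in the 6-endo mode. The closest known reaction type is the palladium-catalysed carbonylative Sonogashira coupling/annulation of 2-iodophenols with terminal arylacetylenes to flavones in a secondary amine. No stereocentre arises, since C2 is still sp2 in 18. Two selectivities matter: ring size, where attack of O1 at C2 (flavone) must beat attack at C3 (five-membered aurone) and is enforced because the amine adduct carries its only leaving group on C2, and CO uptake ahead of direct alkynylation, which the copper-free medium, the CO pressure and the electron-rich aryl-palladium favour. In 8 only the hydroxyl next to iodine is free, O7 being silylated, so no second phenol can trap the acyl-palladium, and the trisubstituted prenyl and 1,2-disubstituted chromene alkenes are too hindered for Heck insertion.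

Step 10
Reactants: 18 7-O-TBS-8-prenyl flavone
Product: 20 (2S)-7-[(tert-butyldimethylsilyl)oxy]-2-(2,2-dimethyl-2H-chromen-6-yl)-8-(3-methylbut-2-en-1-yl)-2,3-dihydro-4H-chromen-4-one, via silyl enol ether 19 (not isolated)
Conditions: Cu(OAc)2 (5 mol %), (S)-DTBM-SEGPHOS (5.5 mol %), (EtO)2MeSiH (1.2 equiv), toluene, −10 °C to rt; then AcOH, THF/H2O, 0 °C
Reagents that add atoms: none
Why: In this asymmetric copper hydride conjugate reduction (1,4-hydrosilylation), a reaction type established for cyclic β,β-disubstituted enones and 2-substituted chromones, the bulky bisphosphine–CuH should add hydride to one face of C2 and set 2S, while the silane traps the copper enolate as 19 so that ketone over-reduction and E1cB opening of ring C are held back, and the unactivated prenyl and chromene alkenes find no proton source in the aprotic medium.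

Step 11
Reactants: 20 (2S)-7-O-TBS flavanone
Product: 21 (2S)-2-(2,2-dimethyl-2H-chromen-6-yl)-7-hydroxy-8-(3-methylbut-2-en-1-yl)-2,3-dihydro-4H-chromen-4-one (target)
Conditions: TBAF, AcOH (1:1), THF, 0 °C
Reagents that add atoms: none
Why: Fluoride cleaves the aryl silyl ether through pentacoordinate silicon and acetic acid protonates the phenoxide at once, so the medium should never become basic enough for enolisation and retro-oxa-Michael opening of ring C, which would racemise C2.

**Compound list**
1 | resorcinol | Oc1cccc(O)c1 | starting material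
2 | 1,3-bis(methoxymethoxy)benzene | COCOc1cccc(OCOC)c1 | intermediate
3 | prenyl bromide | CC(C)=CCBr | starting material
4 | 2-lithio-1,3-bis(methoxymethoxy)benzene | [Li]c1c(OCOC)cccc1OCOC | intermediate
5 | 1,3-bis(methoxymethoxy)-2-(3-methylbut-2-en-1-yl)benzene | CC(C)=CCc1c(OCOC)cccc1OCOC | intermediate
6 | 2-(3-methylbut-2-en-1-yl)benzene-1,3-diol | CC(C)=CCc1c(O)cccc1O | intermediate
7 | 4-iodo-2-(3-methylbut-2-en-1-yl)benzene-1,3-diol | CC(C)=CCc1c(O)ccc(I)c1O | intermediate
8 | 3-[(tert-butyldimethylsilyl)oxy]-6-iodo-2-(3-methylbut-2-en-1-yl)phenol | CC(C)=CCc1c(O[Si](C)(C)C(C)(C)C)ccc(I)c1O | intermediate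
9 | 4-hydroxybenzaldehyde | O=Cc1ccc(O)cc1 | starting material
10 | 2-methylbut-3-yn-2-ol | CC(C)(O)C#C | starting material
11 | 2-methylbut-3-yn-2-yl trifluoroacetate | C#CC(C)(C)OC(=O)C(F)(F)F | intermediate
12 | 4-[(2-methylbut-3-yn-2-yl)oxy]benzaldehyde | C#CC(C)(C)Oc1ccc(C=O)cc1 | intermediate
13 | 2,2-dimethyl-2H-chromene-6-carbaldehyde | O=Cc1ccc2c(c1)C=CC(C)(C)O2 | intermediate
14 | 6-ethynyl-2,2-dimethyl-2H-chromene | C#Cc1ccc2c(c1)C=CC(C)(C)O2 | intermediate
15 | carbon monoxide | [C-]#[O+] | starting material
16 | 1-{4-[(tert-butyldimethylsilyl)oxy]-2-hydroxy-3-prenylphenyl}-3-(2,2-dimethyl-2H-chromen-6-yl)prop-2-yn-1-one | CC(C)=CCc1c(O[Si](C)(C)C(C)(C)C)ccc(C(=O)C#Cc2ccc3c(c2)C=CC(C)(C)O3)c1O | intermediate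
17 | (E)-1-{4-[(tert-butyldimethylsilyl)oxy]-2-hydroxy-3-prenylphenyl}-3-(diethylamino)-3-(2,2-dimethyl-2H-chromen-6-yl)prop-2-en-1-one | CC(C)=CCc1c(O[Si](C)(C)C(C)(C)C)ccc(C(=O)/C=C(\c2ccc3c(c2)C=CC(C)(C)O3)N(CC)CC)c1O | intermediate
18 | 7-[(tert-butyldimethylsilyl)oxy]-2-(2,2-dimethyl-2H-chromen-6-yl)-8-(3-methylbut-2-en-1-yl)-4H-chromen-4-one | CC(C)=CCc1c(O[Si](C)(C)C(C)(C)C)ccc2c1OC(c1ccc3c(c1)C=CC(C)(C)O3)=CC2=O | intermediate
19 | (2S)-7-[(tert-butyldimethylsilyl)oxy]-4-{[diethoxy(methyl)silyl]oxy}-2-(2,2-dimethyl-2H-chromen-6-yl)-8-(3-methylbut-2-en-1-yl)-2H-chromene | CC(C)=CCc1c(O[Si](C)(C)C(C)(C)C)ccc2c1O[C@H](c1ccc3c(c1)C=CC(C)(C)O3)C=C2O[Si](C)(OCC)OCC | intermediate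
20 | (2S)-7-[(tert-butyldimethylsilyl)oxy]-2-(2,2-dimethyl-2H-chromen-6-yl)-8-(3-methylbut-2-en-1-yl)-2,3-dihydro-4H-chromen-4-one | CC(C)=CCc1c(O[Si](C)(C)C(C)(C)C)ccc2c1O[C@H](c1ccc3c(c1)C=CC(C)(C)O3)CC2=O | intermediate
21 | (2S)-2-(2,2-dimethyl-2H-chromen-6-yl)-7-hydroxy-8-(3-methylbut-2-en-1-yl)-2,3-dihydro-4H-chromen-4-one | CC(C)=CCc1c(O)ccc2c1O[C@H](c1ccc3c(c1)C=CC(C)(C)O3)CC2=O | target

**Step count**
Total step count: 11.
Longest linear sequence: 8 steps (steps 1–5, then 9–11). The ring B branch contributes steps 6–8.

**Steps most likely to fail**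

Step 10. Hydride transfer to the cross-conjugated, electron-rich 2-aryl chromone may be sluggish. Facial selectivity may be poor. The metal enolate may also open ring C before the silane traps it, which would cost configuration. The fallback moves the source of chirality from face-selective hydride addition to enantiomer-selective ketone reduction. It sets out from 18. Non-selective 1,4-reduction with L-Selectride (THF, −78 °C) should give the racemic 7-O-TBS flavanone F1. Kinetic resolution by Noyori–Ikariya transfer hydrogenation follows (RuCl[(R,R)-TsDPEN](p-cymene), HCO2H/Et3N, EtOAc, rt, stopped near half conversion). By the usual sense of this catalyst family it should reduce the R ketone to the (2R,4R)-cis-flavan-4-ol F2 and leave the slow-reacting S ketone. Chromatographic separation gives that ketone, and the route is rejoined at 20.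

Step 9. Diethylamine may intercept the acyl-palladium (aminocarbonylation). Alkynylation may occur before CO uptake, or the silyl group may be lost in hot amine. The fallback separates carbon–carbon bond formation from ring closure, so that no nucleophilic amine is present while the acyl-palladium exists. It sets out from 8. Acetylation (Ac2O, pyridine, DMAP) should give 3-[(tert-butyldimethylsilyl)oxy]-6-iodo-2-prenylphenyl acetate F3. A room-temperature carbonylative Sonogashira coupling of F3 with 14 and 15 (PdCl2(PPh3)2, Et3N, CO balloon, THF) should give the isolable O-acetyl ynone F4. Separate treatment of F4 with Et2NH (EtOH, rt to 50 °C) removes the acetate, passes through 16 and 17, and closes ring C. The route is rejoined at 18.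

Step 4. Iodine may attack the prenyl double bond, with the neighbouring phenol then closing onto it, or a second ring iodination may occur. The fallback brings iodine in by metalation instead of electrophilic substitution. It sets out from 5. A second directed ortho-metalation next to one MOM ether (s-BuLi, TMEDA, THF, −78 °C) and a quench with I2 at −78 °C should give 1-iodo-2,4-bis(methoxymethoxy)-3-(3-methylbut-2-en-1-yl)benzene F5. No free phenol is present at that stage to close onto an iodonium ion. Methanolysis of both MOM groups as in step 3 then rejoins the route at 7.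

**Further compounds**
F1 | step 10 | rac-7-[(tert-butyldimethylsilyl)oxy]-2-(2,2-dimethyl-2H-chromen-6-yl)-8-(3-methylbut-2-en-1-yl)-2,3-dihydro-4H-chromen-4-one | CC(C)=CCc1c(O[Si](C)(C)C(C)(C)C)ccc2c1OC(c1ccc3c(c1)C=CC(C)(C)O3)CC2=O
F2 | step 10 | (2R,4R)-7-[(tert-butyldimethylsilyl)oxy]-2-(2,2-dimethyl-2H-chromen-6-yl)-8-(3-methylbut-2-en-1-yl)chroman-4-ol (2,4-cis) | CC(C)=CCc1c(O[Si](C)(C)C(C)(C)C)ccc2c1O[C@@H](c1ccc3c(c1)C=CC(C)(C)O3)C[C@H]2O
F3 | step 9 | 3-[(tert-butyldimethylsilyl)oxy]-6-iodo-2-(3-methylbut-2-en-1-yl)phenyl acetate | CC(C)=CCc1c(O[Si](C)(C)C(C)(C)C)ccc(I)c1OC(C)=O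
F4 | step 9 | 3-[(tert-butyldimethylsilyl)oxy]-6-[3-(2,2-dimethyl-2H-chromen-6-yl)prop-2-ynoyl]-2-(3-methylbut-2-en-1-yl)phenyl acetate | CC(C)=CCc1c(O[Si](C)(C)C(C)(C)C)ccc(C(=O)C#Cc2ccc3c(c2)C=CC(C)(C)O3)c1OC(C)=O
F5 | step 4 | 1-iodo-2,4-bis(methoxymethoxy)-3-(3-methylbut-2-en-1-yl)benzene | CC(C)=CCc1c(OCOC)ccc(I)c1OCOC
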